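**Retrosynthetic overview**

1. The target follows from its 2,6-cis oxan-4-one by axial hydride delivery to C4. That ketone follows from a 2-aryl-6-(2-arylethyl)-2,3-dihydro-4H-pyran-4-one by syn hydrogenation of C5=C6, with loss of both benzyl ethers in the same operation.
2. Key disconnection: the exocyclic bond from ring carbon C6 to the first CH2 of the arylethyl chain. C6 is carried as the lactone carbonyl of an (S)-6-aryl-4-methoxy-5,6-dihydro-2H-pyran-2-one and the chain as a 2-arylethyllithium; addition and acid-induced 1,3-carbonyl transposition give the dihydropyranone in one operation.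
3. Enabling feature: in the oxane ring of the target, C6 lies between O1 and C5 and stands 1,3 to the oxygen on C4. The unit O1–C6–C5–C4(–O) is therefore a latent vinylogous carboxylate, O1–C(=O)–CH=C(OMe), in which C6 is an acyl carbon that takes up exactly one carbanion while the C4 oxygen waits as an enol ether.
4. The lactone comes from O-benzylvanillin and 1,3-dimethoxy-1-(trimethylsilyloxy)buta-1,3-diene by a catalytic enantioselective vinylogous aldol addition and lactonisation. This sets the aryl-bearing centre, which then controls C6 (step 6) and, through the locked chair, C4 (step 7).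
5. Ring order: the oxane ring is the only ring made (lactonisation in step 2) and is kept to the end; both benzene rings are bought in.

Key step: step 5

Assumption: the (S)-BINOL–Ti(OiPr)4 catalyst of step 2 is taken to give the S lactone; if the first run shows the opposite sense, (R)-BINOL is used and nothing else changes.

**Route**

Step 1
Reactants: 1 methyl (E)-3-methoxybut-2-enoate
Product: 3 1,3-dimethoxy-1-(trimethylsilyloxy)buta-1,3-diene, via lithium dienolate 2 (not isolated)
Conditions: LiN(i-Pr)2, THF, −78 °C; then chlorotrimethylsilane, −78 °C to rt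
Reagents that add atoms: chlorotrimethylsilane (C[Si](C)(C)Cl)
Why: γ-Deprotonation of the vinylogous ester gives the extended lithium dienolate, which is silylated on oxygen (silyl ketene acetal formation); no stereocenter is formed and the ketene acetal geometry is lost in step 2.

Step 2
Reactants: 4 4-(benzyloxy)-3-methoxybenzaldehyde; 3 1,3-dimethoxy-1-(trimethylsilyloxy)buta-1,3-diene
Product: 6 (6S)-6-[4-(benzyloxy)-3-methoxyphenyl]-4-methoxy-5,6-dihydro-2H-pyran-2-one, via silyl aldol adduct 5 (not isolated)
Conditions: Ti(OiPr)4 (20 mol %), (S)-BINOL (22 mol %), 4 Å molecular sieves, toluene, 0 °C; then TFA (cat.), CH2Cl2, 0 °C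
Reagents that add atoms: none
Why: Catalytic enantioselective vinylogous Mukaiyama aldol addition followed by acid-promoted lactonisation (a formal hetero-Diels–Alder reaction): the chiral BINOL–titanium Lewis acid binds the aldehyde and leaves one enantioface open to the terminal CH2 of the diene, which sets the aryl-bearing centre as S, and TFA then closes the lactone by 6-exo-trig acyl substitution with loss of methoxytrimethylsilane.

Step 3
Reactants: 7 4-(2-hydroxyethyl)-2-methoxyphenol (homovanillyl alcohol)
Product: 8 2-[4-(benzyloxy)-3-methoxyphenyl]ethan-1-ol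
Conditions: benzyl bromide, K2CO3, acetone, reflux
Reagents that add atoms: benzyl bromide (BrCc1ccccc1)
Why: Williamson ether synthesis; K2CO3 deprotonates the phenol but not the aliphatic alcohol, so only the phenolic oxygen is benzylated.

Step 4
Reactants: 8 2-[4-(benzyloxy)-3-methoxyphenyl]ethan-1-ol
Product: 9 1-(benzyloxy)-4-(2-iodoethyl)-2-methoxybenzene
Conditions: PPh3, imidazole, iodine, CH2Cl2, 0 °C to rt
Reagents that add atoms: iodine (II)
Why: Appel-type iodination; the primary alcohol is activated as an oxyphosphonium ion and displaced by iodide in an SN2 reaction, with no stereocenter involved.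

Step 5
Reactants: 9 1-(benzyloxy)-4-(2-iodoethyl)-2-methoxybenzene; 6 (6S)-6-[4-(benzyloxy)-3-methoxyphenyl]-4-methoxy-5,6-dihydro-2H-pyran-2-one
Product: 12 (2S)-2-[4-(benzyloxy)-3-methoxyphenyl]-6-{2-[4-(benzyloxy)-3-methoxyphenyl]ethyl}-2,3-dihydro-4H-pyran-4-one, via alkyllithium 10 (not isolated), via lithium lactolate 11 (not isolated)
Conditions: t-BuLi (2.1 equiv), Et2O–pentane, −78 °C; then transfer into 6 in THF, −78 °C; then 1 M HCl, THF, 0 °C
Reagents that add atoms: water (O)
Why: Iodine–lithium exchange converts 9 into the primary alkyllithium 10, which adds to the lactone carbonyl of 6 (C2 of 6, the future C6 of the target ring), the only electrophilic carbon of the vinylogous carbonate O1–C2(=O)–C3=C4(OMe), and the cyclic lithium lactolate 11 persists at −78 °C, so that no ketone is free for a second addition. On acidification the hemiketal ionises to an oxocarbenium ion stabilised by the 4-methoxy group, water adds at C4, methanol leaves, and the carbonyl group reappears at C4 with the new enol ether double bond between the former C3 and C2. The closest known reaction type is the Stork–Danheiser alkylative 1,3-carbonyl transposition of β-alkoxy enones, in its lactone variant in which alkyllithium reagents turn 6-substituted 4-methoxy-5,6-dihydro-2H-pyran-2-ones into 2,6-disubstituted 2,3-dihydro-4H-pyran-4-ones. No ring is closed for the first time: the oxane ring of 6 is kept, and if 11 opens to the δ-hydroxy enone during work-up it closes again by 6-exo-trig hemiketalisation of the benzylic hydroxyl group on the new ketone, the only ring size within reach. No stereocenter is created, because the new ring carbon becomes sp2 and is set later in step 6, and the S centre that carries the aryl group has no acidic hydrogen under these conditions and keeps its C–O bond as long as the acid is dilute and cold. The step needs carbonyl addition to win over deprotonation of the γ-methylene (C5 of 6) and over double addition; the substrate secures this because its α-carbon is vinylic and carries no acidic hydrogen and because the tetrahedral adduct is held in the ring, supported by inverse addition at −78 °C.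

Step 6
Reactants: 12 (2S)-2-[4-(benzyloxy)-3-methoxyphenyl]-6-{2-[4-(benzyloxy)-3-methoxyphenyl]ethyl}-2,3-dihydro-4H-pyran-4-one
Product: 13 (2S,6S)-2-(4-hydroxy-3-methoxyphenyl)-6-[2-(4-hydroxy-3-methoxyphenyl)ethyl]oxan-4-one
Conditions: H2 (1 atm), 10% Pd/C, EtOAc, rt
Reagents that add atoms: none
Why: Heterogeneous hydrogenation; hydrogen is delivered syn to the C5=C6 bond from the ring face opposite to the pseudo-equatorial C2 aryl group, which sets C6 as S (2,6-cis), and both aryl benzyl ethers are cleaved by hydrogenolysis in the same operation.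

Step 7
Reactants: 13 (2S,6S)-2-(4-hydroxy-3-methoxyphenyl)-6-[2-(4-hydroxy-3-methoxyphenyl)ethyl]oxan-4-one
Product: 14 (2S,4R,6S)-2-(4-hydroxy-3-methoxyphenyl)-6-[2-(4-hydroxy-3-methoxyphenyl)ethyl]oxan-4-ol
Conditions: NaBH4, MeOH, −20 °C
Reagents that add atoms: none
Why: Hydride reduction of a chair locked by two equatorial substituents; the small reagent NaBH4 attacks the C4 carbonyl along the axial trajectory (torsional control) and should give the equatorial alcohol (4R), which is the all-cis target.

**Compound list**

1 | methyl (E)-3-methoxybut-2-enoate | CO/C(C)=C/C(=O)OC | starting material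
2 | lithium 1,3-dimethoxybuta-1,3-dien-1-olate | [Li+].[O-]C(OC)=CC(OC)=C | intermediate
3 | 1,3-dimethoxy-1-(trimethylsilyloxy)buta-1,3-diene (ketene acetal geometry as formed) | C=C(OC)C=C(OC)O[Si](C)(C)C | intermediate
4 | 4-(benzyloxy)-3-methoxybenzaldehyde | O=Cc1ccc(OCc2ccccc2)c(OC)c1 | starting material
5 | methyl (2E,5S)-5-[4-(benzyloxy)-3-methoxyphenyl]-3-methoxy-5-(trimethylsilyloxy)pent-2-enoate | COC(=O)/C=C(/OC)C[C@H](O[Si](C)(C)C)c1ccc(OCc2ccccc2)c(OC)c1 | intermediate
6 | (6S)-6-[4-(benzyloxy)-3-methoxyphenyl]-4-methoxy-5,6-dihydro-2H-pyran-2-one | COC1=CC(=O)O[C@H](c2ccc(OCc3ccccc3)c(OC)c2)C1 | intermediate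
7 | 4-(2-hydroxyethyl)-2-methoxyphenol | COc1cc(CCO)ccc1O | starting material
8 | 2-[4-(benzyloxy)-3-methoxyphenyl]ethan-1-ol | COc1cc(CCO)ccc1OCc1ccccc1 | intermediate
9 | 1-(benzyloxy)-4-(2-iodoethyl)-2-methoxybenzene | COc1cc(CCI)ccc1OCc1ccccc1 | intermediate
10 | {2-[4-(benzyloxy)-3-methoxyphenyl]ethyl}lithium | [Li]CCc1ccc(OCc2ccccc2)c(OC)c1 | intermediate
11 | lithium (6S)-6-[4-(benzyloxy)-3-methoxyphenyl]-2-{2-[4-(benzyloxy)-3-methoxyphenyl]ethyl}-4-methoxy-5,6-dihydro-2H-pyran-2-olate (both configurations at C2) | [Li+].[O-]C1(CCc2ccc(OCc3ccccc3)c(OC)c2)C=C(OC)C[C@@H](c2ccc(OCc3ccccc3)c(OC)c2)O1 | intermediate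
12 | (2S)-2-[4-(benzyloxy)-3-methoxyphenyl]-6-{2-[4-(benzyloxy)-3-methoxyphenyl]ethyl}-2,3-dihydro-4H-pyran-4-one | O=C1C=C(CCc2ccc(OCc3ccccc3)c(OC)c2)O[C@H](c2ccc(OCc3ccccc3)c(OC)c2)C1 | intermediate
13 | (2S,6S)-2-(4-hydroxy-3-methoxyphenyl)-6-[2-(4-hydroxy-3-methoxyphenyl)ethyl]oxan-4-one | COc1cc(CC[C@H]2CC(=O)C[C@@H](c3ccc(O)c(OC)c3)O2)ccc1O | intermediate
14 | (2S,4R,6S)-2-(4-hydroxy-3-methoxyphenyl)-6-[2-(4-hydroxy-3-methoxyphenyl)ethyl]oxan-4-ol (all-cis) | COc1cc(CC[C@H]2C[C@@H](O)C[C@@H](c3ccc(O)c(OC)c3)O2)ccc1O | target

**Step count and risks**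

Total step count: 7. Longest linear sequence: 5 steps (3, 4, 5, 6, 7; the branch 1, 2, 5, 6, 7 is equally long).

Step 5. The risk is proton abstraction from the γ-methylene (C5 of 6) by the basic primary alkyllithium, followed by β-elimination of the ring oxygen, in competition with carbonyl addition; opening of the lactolate before the quench would also allow a second addition. The fallback makes the same bond with a carbanion that is too weakly basic for this. Setting out from 4, Seyferth–Gilbert homologation with dimethyl (1-diazo-2-oxopropyl)phosphonate and K2CO3 in MeOH gives 1-(benzyloxy)-4-ethynyl-2-methoxybenzene F1. After deprotonation with n-BuLi in THF at −78 °C it is added to the carbonyl group of 6, and the same cold dilute-acid treatment gives (2S)-2-[4-(benzyloxy)-3-methoxyphenyl]-6-{[4-(benzyloxy)-3-methoxyphenyl]ethynyl}-2,3-dihydro-4H-pyran-4-one F2. Hydrogenation over 10% Pd/C then saturates the triple bond and the ring double bond and cleaves both benzyl ethers, and the route is rejoined at 13.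

Step 2. The risk is weak enantiofacial discrimination together with slow turnover, because the electron-rich aldehyde binds the Lewis acid strongly and reacts sluggishly. In the fallback the aryl carbinol centre is set by a Brønsted acid-catalysed propargylation and the lactone is built around it. Setting out from 4, allenylboronic acid pinacol ester and a chiral BINOL-derived phosphoric acid (the antipode that gives the S alcohol) give (1S)-1-[4-(benzyloxy)-3-methoxyphenyl]but-3-yn-1-ol F3. Its dianion (n-BuLi, 2 equiv, THF, −78 °C) is acylated on carbon with methyl chloroformate to methyl (5S)-5-[4-(benzyloxy)-3-methoxyphenyl]-5-hydroxypent-2-ynoate F4. NaOMe in MeOH adds methoxide to the ynoate and the hydroxyl group closes the lactone, which returns the route to 6.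

Step 6. The risk is incomplete facial selectivity on the catalyst surface and hydrogenolytic opening of the C2–O1 bond, which in 12 is a vinylogous benzyl ester, before the double bond is saturated. In the fallback C6 is set by a homogeneous hydride. Setting out from 12, conjugate reduction with LiBH(s-Bu)3 in THF at −78 °C (axial hydride attack at C6 through a chair-like transition state) gives (2S,6S)-2-[4-(benzyloxy)-3-methoxyphenyl]-6-{2-[4-(benzyloxy)-3-methoxyphenyl]ethyl}oxan-4-one F5. NaBH4 in MeOH gives (2S,4R,6S)-2-[4-(benzyloxy)-3-methoxyphenyl]-6-{2-[4-(benzyloxy)-3-methoxyphenyl]ethyl}oxan-4-ol F6. The two benzyl ethers are then removed by transfer hydrogenolysis (10% Pd/C, cyclohexa-1,4-diene, EtOH), now on a saturated ring, and the route is rejoined at the target 14.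

**Further compounds**

F1 | step 5 | 1-(benzyloxy)-4-ethynyl-2-methoxybenzene | C#Cc1ccc(OCc2ccccc2)c(OC)c1
F2 | step 5 | (2S)-2-[4-(benzyloxy)-3-methoxyphenyl]-6-{[4-(benzyloxy)-3-methoxyphenyl]ethynyl}-2,3-dihydro-4H-pyran-4-one | O=C1C=C(C#Cc2ccc(OCc3ccccc3)c(OC)c2)O[C@H](c2ccc(OCc3ccccc3)c(OC)c2)C1
F3 | step 2 | (1S)-1-[4-(benzyloxy)-3-methoxyphenyl]but-3-yn-1-ol | C#CC[C@H](O)c1ccc(OCc2ccccc2)c(OC)c1
F4 | step 2 | methyl (5S)-5-[4-(benzyloxy)-3-methoxyphenyl]-5-hydroxypent-2-ynoate | COC(=O)C#CC[C@H](O)c1ccc(OCc2ccccc2)c(OC)c1
F5 | step 6 | (2S,6S)-2-[4-(benzyloxy)-3-methoxyphenyl]-6-{2-[4-(benzyloxy)-3-methoxyphenyl]ethyl}oxan-4-one | COc1cc(CC[C@H]2CC(=O)C[C@@H](c3ccc(OCc4ccccc4)c(OC)c3)O2)ccc1OCc1ccccc1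
F6 | step 6 | (2S,4R,6S)-2-[4-(benzyloxy)-3-methoxyphenyl]-6-{2-[4-(benzyloxy)-3-methoxyphenyl]ethyl}oxan-4-ol | COc1cc(CC[C@H]2C[C@@H](O)C[C@@H](c3ccc(OCc4ccccc4)c(OC)c3)O2)ccc1OCc1ccccc1
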